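**Strategy.** The plan rests on cutting the bond between the two oxygenated carbons of the tropolone ring: carbonyl carbon a and hydroxyl-bearing carbon g (ring atoms a, b, c, d, e, f, g; c carries a chroman, e and f are the fusion carbons to the benzo ring). Both carbons are aldehyde-derived, so one reductive ketyl (pinacol) coupling with SmI2 forms the a–g bond and closes the seven-membered ring. The precursor is an octabenzylated benzaldehyde (g) whose ortho position carries a trisubstituted c=d alkene with CH2CHO (b, a) cis to the arene, both (2R,3R)-chromans being in place; the two aldehydes are unveiled together by neutral oxidation just before the coupling.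

Key step: step 20

Remarks on the chemistry
- By the sequence rules the c=d alkene of the dialdehyde is E, not Z, because on carbon c the chroman C-2 (O,C,H) outranks CH2CHO (C,H,H); what the ring closure needs is arene and CH2CHO on the same side.
- The pinacol diol is carried as a mixture of carbinol diastereomers (cis expected), since both centres become sp2 one step later; the benzotropolone is drawn as one of its two rapidly interconverting tautomers.
- Both chromans are built from one chiral aldehyde; "ring A" is the phloroglucinol-type ring of each chroman; organometallic intermediates are drawn as monomers.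
- 1,3,5-Trifluorobenzene, (R)-glycidyl trityl ether and 3,4-bis(benzyloxy)phenol are taken as purchasable.

**Route**

Step 1
Reactants: 1 1,3,5-trifluorobenzene
Product: 2 1,3-bis(benzyloxy)-5-fluorobenzene
Conditions: BnOH (2.05 equiv), NaH (2.1 equiv), THF/DMF, 0 to 50 °C
Reagents that add atoms: benzyl alcohol, OCc1ccccc1
Why: Double nucleophilic aromatic substitution (SNAr) by sodium benzyloxide should stop after two fluorides because each exchange of fluorine for an alkoxy group makes the remaining C–F bond less reactive.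

Step 2
Reactants: 2 1,3-bis(benzyloxy)-5-fluorobenzene; 3 (R)-glycidyl trityl ether
Product: 5 (2R)-1-[2,4-bis(benzyloxy)-6-fluorophenyl]-3-(trityloxy)propan-2-ol, via aryllithium 4 (not isolated)
Conditions: n-BuLi (1.05 equiv), THF, −78 °C; then 3, BF3·OEt2, −78 °C; aq. NaHCO3
Reagents that add atoms: none
Why: Directed ortho-lithiation at the most acidic site between fluorine and benzyloxy, then BF3-assisted epoxide opening at the terminal carbon, joins ring A to the three-carbon unit without touching the stereocentre of 3, which becomes C-3 of a chroman.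

Step 3
Reactants: 5 (2R)-1-[2,4-bis(benzyloxy)-6-fluorophenyl]-3-(trityloxy)propan-2-ol
Product: 6 (2R)-2-(benzyloxy)-1-[2,4-bis(benzyloxy)-6-fluorophenyl]-3-(trityloxy)propane
Conditions: NaH, BnBr, Bu4NI (cat.), THF/DMF, 0 °C to rt
Reagents that add atoms: benzyl bromide, BrCc1ccccc1
Why: Williamson etherification of the secondary alkoxide is fast at 0 °C, well below the temperature at which the alkoxide could displace the ring fluoride.

Step 4
Reactants: 6 (2R)-2-(benzyloxy)-1-[2,4-bis(benzyloxy)-6-fluorophenyl]-3-(trityloxy)propane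
Product: 7 (2R)-2-(benzyloxy)-3-[2,4-bis(benzyloxy)-6-fluorophenyl]propan-1-ol
Conditions: TsOH·H2O (cat.), MeOH/CH2Cl2, rt
Reagents that add atoms: none
Why: Acid-catalysed solvolysis (detritylation) removes only the trityl ether, since benzyl ethers and the aryl fluoride are inert to dilute sulfonic acid in methanol.

Step 5
Reactants: 7 (2R)-2-(benzyloxy)-3-[2,4-bis(benzyloxy)-6-fluorophenyl]propan-1-ol
Product: 8 (2R)-2-(benzyloxy)-3-[2,4-bis(benzyloxy)-6-fluorophenyl]propanal
Conditions: Dess–Martin periodinane, pyridine, CH2Cl2, 0 °C to rt; used at once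
Reagents that add atoms: none
Why: Dess–Martin oxidation gives the α-benzyloxy aldehyde under near-neutral conditions that should not epimerise the α-centre.

Step 6
Reactants: 8 (2R)-2-(benzyloxy)-3-[2,4-bis(benzyloxy)-6-fluorophenyl]propanal
Product: 10 (3R,4R)-4-(benzyloxy)-5-[2,4-bis(benzyloxy)-6-fluorophenyl]pent-1-yn-3-ol, via silylated alkynol 9 (not isolated)
Conditions: Me3SiC≡CH, n-BuLi, Et2O, −78 °C; ZnBr2, 0 °C; then 8, −78 to 0 °C; aq. NH4Cl; then K2CO3 (cat.), MeOH, rt
Reagents that add atoms: ethynyltrimethylsilane, C#C[Si](C)(C)C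
Why: Chelation-controlled (Cram chelate) addition of the alkynylzinc bromide to the α-benzyloxy aldehyde brings the alkyne in from the face of the zinc chelate opposite the CH2Ar arm and so sets the new carbinol as the syn (3R,4R) isomer, after which methanolysis frees the terminal alkyne.

Step 7
Reactants: 11 3,4-bis(benzyloxy)phenol
Product: 12 4,5-bis(benzyloxy)-2-bromophenol
Conditions: NBS (1.0 equiv), MeCN, −20 to 0 °C
Reagents that add atoms: N-bromosuccinimide, O=C1CCC(=O)N1Br
Why: Electrophilic aromatic bromination goes to the unhindered position ortho to the free hydroxyl and para to a benzyloxy group, the most activated open site of the ring.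

Step 8
Reactants: 12 4,5-bis(benzyloxy)-2-bromophenol
Product: 13 5,6-bis(benzyloxy)-3-bromo-2-hydroxybenzaldehyde
Conditions: MgCl2, Et3N, (CH2O)n, MeCN, reflux; aq. HCl
Reagents that add atoms: paraformaldehyde (as formaldehyde), C=O
Why: Magnesium-mediated ortho-formylation of the phenoxide can only take place at the one remaining ortho position, between OH and OBn, because the other ortho site now carries bromine.

Step 9
Reactants: 13 5,6-bis(benzyloxy)-3-bromo-2-hydroxybenzaldehyde
Product: 14 3,4-bis(benzyloxy)-6-bromo-2-(hydroxymethyl)phenol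
Conditions: NaBH4, THF/MeOH, 0 °C
Reagents that add atoms: none
Why: Borohydride reduction converts the aldehyde into the benzylic alcohol and leaves the aryl bromide and the benzyl ethers untouched.

Step 10
Reactants: 14 3,4-bis(benzyloxy)-6-bromo-2-(hydroxymethyl)phenol
Product: 15 5,6-bis(benzyloxy)-8-bromo-2,2-dimethyl-4H-1,3-benzodioxine
Conditions: 2,2-dimethoxypropane, PPTS (cat.), acetone, rt
Reagents that add atoms: 2,2-dimethoxypropane, COC(C)(C)OC
Why: Acid-catalysed transacetalisation closes the six-membered isopropylidene acetal across the phenol and the ortho-hydroxymethyl group, masking both acidic OH groups in one step for the organometallic chemistry that follows.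

Step 11
Reactants: 15 5,6-bis(benzyloxy)-8-bromo-2,2-dimethyl-4H-1,3-benzodioxine; 8 (2R)-2-(benzyloxy)-3-[2,4-bis(benzyloxy)-6-fluorophenyl]propanal
Product: 18 (1R,2R)-2-(benzyloxy)-3-[2,4-bis(benzyloxy)-6-fluorophenyl]-1-[5,6-bis(benzyloxy)-2,2-dimethyl-4H-1,3-benzodioxin-8-yl]propan-1-ol, via aryllithium 16 (not isolated), via arylmagnesium bromide 17 (not isolated)
Conditions: n-BuLi, THF, −78 °C; MgBr2·OEt2, −78 to −20 °C; then 8, CH2Cl2, −78 °C; aq. NH4Cl
Reagents that add atoms: none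
Why: Bromine–lithium exchange, transmetalation to magnesium and chelation-controlled (Cram chelate) Grignard addition to the α-benzyloxy aldehyde should give the syn (1R,2R) alcohol, the aryl group entering the magnesium chelate from the face opposite the CH2Ar substituent.

Step 12
Reactants: 18 syn alcohol (1R,2R)
Product: 19 (2R,3R)-3,5,7-tris(benzyloxy)-2-[5,6-bis(benzyloxy)-2,2-dimethyl-4H-1,3-benzodioxin-8-yl]chromane
Conditions: KN(SiMe3)2 (1.2 equiv), THF/DMF, 0 to 60 °C
Reagents that add atoms: none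
Why: Intramolecular SNAr displacement of fluoride by the benzylic alkoxide closes the six-membered pyran ring with retention at C-2, because the C–O bond at that stereocentre is never broken, so the syn alcohol becomes the 2,3-cis (2R,3R) chroman.

Step 13
Reactants: 19 acetonide-protected chroman
Product: 20 3,4-bis(benzyloxy)-2-(hydroxymethyl)-6-[(2R,3R)-3,5,7-tris(benzyloxy)chroman-2-yl]phenol
Conditions: AcOH/H2O/THF (3:1:1), 45 °C
Reagents that add atoms: none
Why: Mild aqueous acid hydrolysis of the isopropylidene acetal frees the phenol and the benzylic alcohol while the benzyl ethers and the chroman survive, and water as the medium returns any transient ortho-quinone methide to the alcohol.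

Step 14
Reactants: 20 phenol with ortho-hydroxymethyl group
Product: 21 3,4-bis(benzyloxy)-2-(hydroxymethyl)-6-[(2R,3R)-3,5,7-tris(benzyloxy)chroman-2-yl]phenyl trifluoromethanesulfonate
Conditions: PhNTf2, Et3N, CH2Cl2, 0 °C to rt
Reagents that add atoms: N-phenylbis(trifluoromethanesulfonimide), O=S(=O)(N(c1ccccc1)S(=O)(=O)C(F)(F)F)C(F)(F)F
Why: O-Sulfonylation with this mild triflyl donor is selective for the phenoxide over the neutral primary alcohol, so the aryl triflate forms without protection of the hydroxymethyl group.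

Step 15
Reactants: 21 aryl triflate; 10 (3R,4R)-4-(benzyloxy)-5-[2,4-bis(benzyloxy)-6-fluorophenyl]pent-1-yn-3-ol
Product: 22 aryl alkynol (3R,4R)-4-(benzyloxy)-5-[2,4-bis(benzyloxy)-6-fluorophenyl]-1-{3,4-bis(benzyloxy)-2-(hydroxymethyl)-6-[(2R,3R)-3,5,7-tris(benzyloxy)chroman-2-yl]phenyl}pent-1-yn-3-ol
Conditions: PdCl2(PPh3)2 (5 mol%), CuI (10 mol%), Bu4NI, Et3N/DMF, 60 °C
Reagents that add atoms: none
Why: Sonogashira coupling tolerates both free hydroxyl groups and, because the incoming alkynyl group is linear, should cope with the two ortho substituents of the triflate.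

Step 16
Reactants: 22 aryl alkynol
Product: 24 dienol (arene cis to vinyl; 3R,4R), via alkenylmagnesium chelate 23 (not isolated)
Conditions: CH2=CHMgCl (6 equiv), THF/toluene, 0 to 70 °C; aq. NH4Cl, 0 °C
Reagents that add atoms: vinylmagnesium chloride, C=C[Mg]Cl
Why: Alkoxide-directed anti-carbomagnesiation of the propargylic alcohol places the vinyl group on the alkyne carbon next to the carbinol and magnesium on the aryl-bearing carbon within a five-membered magnesium chelate, so that protonation gives the trisubstituted alkene with the arene cis to the vinyl group.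

Step 17
Reactants: 24 dienol
Product: 25 bis-chroman dienyl benzyl alcohol
Conditions: KN(SiMe3)2 (2.3 equiv), THF/DMF, 0 to 60 °C
Reagents that add atoms: none
Why: A second intramolecular SNAr etherification closes the other pyran ring through the allylic alkoxide with retention, turning the syn (3R,4R) alcohol into the 2,3-cis (2R,3R) chroman, while the primary alkoxide has no ring of reasonable size to close.

Step 18
Reactants: 25 bis-chroman dienyl benzyl alcohol
Product: 27 diol (3E)-4-{3,4-bis(benzyloxy)-2-(hydroxymethyl)-6-[(2R,3R)-3,5,7-tris(benzyloxy)chroman-2-yl]phenyl}-3-[(2R,3R)-3,5,7-tris(benzyloxy)chroman-2-yl]but-3-en-1-ol, via organoborane 26 (not isolated)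
Conditions: 9-BBN (3 equiv), THF, 0 °C to rt; then NaOH, H2O2, 0 °C
Reagents that add atoms: hydrogen peroxide, OO
Why: Hydroboration–oxidation with the bulky 9-BBN is selective for the terminal vinyl group over the hindered trisubstituted styrene-type alkene and gives the anti-Markovnikov primary alcohol, which supplies carbons b and a.

Step 19
Reactants: 27 diol
Product: 28 dialdehyde 2,3-bis(benzyloxy)-6-{(1E)-4-oxo-2-[(2R,3R)-3,5,7-tris(benzyloxy)chroman-2-yl]but-1-en-1-yl}-5-[(2R,3R)-3,5,7-tris(benzyloxy)chroman-2-yl]benzaldehyde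
Conditions: Dess–Martin periodinane (3 equiv), pyridine, CH2Cl2, 0 °C to rt; crude product used at once
Reagents that add atoms: none
Why: Double Dess–Martin oxidation unveils the aryl aldehyde and the β,γ-unsaturated aliphatic aldehyde together under buffered neutral conditions, which should keep the alkene from migrating into conjugation.

Step 20
Reactants: 28 dialdehyde
Product: 29 pinacol diol 3,4-bis(benzyloxy)-1,8-bis[(2R,3R)-3,5,7-tris(benzyloxy)chroman-2-yl]-6,7-dihydro-5H-benzo[7]annulene-5,6-diol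
Conditions: SmI2 (3 equiv, 0.1 M in THF), slow addition of 28 to 0.005 M, −78 °C to rt; aq. NH4Cl
Reagents that add atoms: none
Why: Divalent samarium transfers one electron to the more easily reduced aryl aldehyde, the samarium-bound ketyl at carbon g adds to the samarium-coordinated aliphatic carbonyl carbon a, and a second electron transfer converts the resulting oxygen radical into the samarium diolate that is protonated on work-up. The closest known reaction type is the SmI2-promoted intramolecular pinacol coupling of dialdehydes to cyclic cis-diols. The seven-membered ring a–b–c–d–e–f–g closes by 7-exo-trig attack of the ketyl radical on the C=O group. Two carbinol centres arise at a and g; the samarium bridge between the two oxygens should favour the cis-diol, but no control is required because both centres become sp2 in step 21. The step needs cyclisation to win over intermolecular coupling and over simple reduction of either aldehyde, which is secured by the cis arrangement of arene and CH2CHO on the c=d alkene, by chelation of both carbonyl oxygens to samarium and by high dilution. Addition of the ketyl to the alkene is not expected to compete because it would need a 4-exo or 5-endo closure.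

Step 21
Reactants: 29 pinacol diol
Product: 31 octa-O-benzyltheaflavin (benzotropolone), via diketone 30 (not isolated)
Conditions: (COCl)2, DMSO, CH2Cl2, −78 °C; Et3N, −78 °C to rt
Reagents that add atoms: none
Why: Double Swern oxidation of the vicinal diol should give the 1,2-diketone without C–C cleavage, and its doubly activated CH2 group (carbon b) enolises under the amine base to the aromatic benzotropolone.

Step 22
Reactants: 31 octa-O-benzyltheaflavin
Product: 32 theaflavin
Conditions: H2 (1 atm), Pd(OH)2/C, THF/MeOH, rt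
Reagents that add atoms: none
Why: Catalytic hydrogenolysis should cleave all eight benzyl ethers under mild conditions that the aromatic benzotropolone and the cyclic ether bonds of the chromans are expected to survive.

**Compound list**

1 | 1,3,5-trifluorobenzene | Fc1cc(F)cc(F)c1 | starting material
2 | 1,3-bis(benzyloxy)-5-fluorobenzene | Fc1cc(OCc2ccccc2)cc(OCc2ccccc2)c1 | intermediate
3 | (R)-glycidyl trityl ether, (2R)-2-[(trityloxy)methyl]oxirane | C(c1ccccc1)(c1ccccc1)(c1ccccc1)OC[C@H]1CO1 | starting material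
4 | [2,4-bis(benzyloxy)-6-fluorophenyl]lithium | [Li]c1c(F)cc(OCc2ccccc2)cc1OCc1ccccc1 | intermediate (not isolated)
5 | (2R)-1-[2,4-bis(benzyloxy)-6-fluorophenyl]-3-(trityloxy)propan-2-ol | C(c1ccccc1)(c1ccccc1)(c1ccccc1)OC[C@H](O)Cc1c(F)cc(OCc2ccccc2)cc1OCc1ccccc1 | intermediate
6 | (2R)-2-(benzyloxy)-1-[2,4-bis(benzyloxy)-6-fluorophenyl]-3-(trityloxy)propane | C(c1ccccc1)(c1ccccc1)(c1ccccc1)OC[C@H](OCc1ccccc1)Cc1c(F)cc(OCc2ccccc2)cc1OCc1ccccc1 | intermediate
7 | (2R)-2-(benzyloxy)-3-[2,4-bis(benzyloxy)-6-fluorophenyl]propan-1-ol | OC[C@H](OCc1ccccc1)Cc1c(F)cc(OCc2ccccc2)cc1OCc1ccccc1 | intermediate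
8 | (2R)-2-(benzyloxy)-3-[2,4-bis(benzyloxy)-6-fluorophenyl]propanal | O=C[C@H](OCc1ccccc1)Cc1c(F)cc(OCc2ccccc2)cc1OCc1ccccc1 | intermediate
9 | (3R,4R)-4-(benzyloxy)-5-[2,4-bis(benzyloxy)-6-fluorophenyl]-1-(trimethylsilyl)pent-1-yn-3-ol | C[Si](C)(C)C#C[C@@H](O)[C@H](OCc1ccccc1)Cc1c(F)cc(OCc2ccccc2)cc1OCc1ccccc1 | intermediate (not isolated)
10 | (3R,4R)-4-(benzyloxy)-5-[2,4-bis(benzyloxy)-6-fluorophenyl]pent-1-yn-3-ol | C#C[C@@H](O)[C@H](OCc1ccccc1)Cc1c(F)cc(OCc2ccccc2)cc1OCc1ccccc1 | intermediate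
11 | 3,4-bis(benzyloxy)phenol | Oc1ccc(OCc2ccccc2)c(OCc2ccccc2)c1 | starting material
12 | 4,5-bis(benzyloxy)-2-bromophenol | Oc1cc(OCc2ccccc2)c(OCc2ccccc2)cc1Br | intermediate
13 | 5,6-bis(benzyloxy)-3-bromo-2-hydroxybenzaldehyde | O=Cc1c(O)c(Br)cc(OCc2ccccc2)c1OCc1ccccc1 | intermediate
14 | 3,4-bis(benzyloxy)-6-bromo-2-(hydroxymethyl)phenol | OCc1c(O)c(Br)cc(OCc2ccccc2)c1OCc1ccccc1 | intermediate
15 | 5,6-bis(benzyloxy)-8-bromo-2,2-dimethyl-4H-1,3-benzodioxine | CC1(C)OCc2c(O1)c(Br)cc(OCc1ccccc1)c2OCc1ccccc1 | intermediate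
16 | [5,6-bis(benzyloxy)-2,2-dimethyl-4H-1,3-benzodioxin-8-yl]lithium | CC1(C)OCc2c(O1)c([Li])cc(OCc1ccccc1)c2OCc1ccccc1 | intermediate (not isolated)
17 | [5,6-bis(benzyloxy)-2,2-dimethyl-4H-1,3-benzodioxin-8-yl]magnesium bromide | CC1(C)OCc2c(O1)c([Mg]Br)cc(OCc1ccccc1)c2OCc1ccccc1 | intermediate (not isolated)
18 | (1R,2R)-2-(benzyloxy)-3-[2,4-bis(benzyloxy)-6-fluorophenyl]-1-[5,6-bis(benzyloxy)-2,2-dimethyl-4H-1,3-benzodioxin-8-yl]propan-1-ol | CC1(C)OCc2c(O1)c(cc(OCc1ccccc1)c2OCc1ccccc1)[C@@H](O)[C@H](OCc1ccccc1)Cc1c(F)cc(OCc2ccccc2)cc1OCc1ccccc1 | intermediate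
19 | (2R,3R)-3,5,7-tris(benzyloxy)-2-[5,6-bis(benzyloxy)-2,2-dimethyl-4H-1,3-benzodioxin-8-yl]chromane | CC1(C)OCc2c(O1)c(cc(OCc1ccccc1)c2OCc1ccccc1)[C@H]1Oc2cc(OCc3ccccc3)cc(OCc3ccccc3)c2C[C@H]1OCc1ccccc1 | intermediate
20 | 3,4-bis(benzyloxy)-2-(hydroxymethyl)-6-[(2R,3R)-3,5,7-tris(benzyloxy)chroman-2-yl]phenol | OCc1c(O)c(cc(OCc2ccccc2)c1OCc1ccccc1)[C@H]1Oc2cc(OCc3ccccc3)cc(OCc3ccccc3)c2C[C@H]1OCc1ccccc1 | intermediate
21 | 3,4-bis(benzyloxy)-2-(hydroxymethyl)-6-[(2R,3R)-3,5,7-tris(benzyloxy)chroman-2-yl]phenyl trifluoromethanesulfonate | OCc1c(OS(=O)(=O)C(F)(F)F)c(cc(OCc2ccccc2)c1OCc1ccccc1)[C@H]1Oc2cc(OCc3ccccc3)cc(OCc3ccccc3)c2C[C@H]1OCc1ccccc1 | intermediate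
22 | (3R,4R)-4-(benzyloxy)-5-[2,4-bis(benzyloxy)-6-fluorophenyl]-1-{3,4-bis(benzyloxy)-2-(hydroxymethyl)-6-[(2R,3R)-3,5,7-tris(benzyloxy)chroman-2-yl]phenyl}pent-1-yn-3-ol | OCc1c(C#C[C@@H](O)[C@H](OCc2ccccc2)Cc2c(F)cc(OCc3ccccc3)cc2OCc2ccccc2)c(cc(OCc2ccccc2)c1OCc1ccccc1)[C@H]1Oc2cc(OCc3ccccc3)cc(OCc3ccccc3)c2C[C@H]1OCc1ccccc1 | intermediate
23 | alkenylmagnesium chloride of 24 with both hydroxyls as chloromagnesium alkoxides (magnesium on the aryl-bearing alkene carbon, cis to the carbinol; chelate drawn open) | Cl[Mg]OCc1c(/C([Mg]Cl)=C(\C=C)[C@@H](O[Mg]Cl)[C@H](OCc2ccccc2)Cc2c(F)cc(OCc3ccccc3)cc2OCc2ccccc2)c(cc(OCc2ccccc2)c1OCc1ccccc1)[C@H]1Oc2cc(OCc3ccccc3)cc(OCc3ccccc3)c2C[C@H]1OCc1ccccc1 | intermediate (not isolated)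
24 | (1E,3R,4R)-4-(benzyloxy)-5-[2,4-bis(benzyloxy)-6-fluorophenyl]-1-{3,4-bis(benzyloxy)-2-(hydroxymethyl)-6-[(2R,3R)-3,5,7-tris(benzyloxy)chroman-2-yl]phenyl}-2-ethenylpent-1-en-3-ol (arene cis to ethenyl) | OCc1c(/C=C(\C=C)[C@@H](O)[C@H](OCc2ccccc2)Cc2c(F)cc(OCc3ccccc3)cc2OCc2ccccc2)c(cc(OCc2ccccc2)c1OCc1ccccc1)[C@H]1Oc2cc(OCc3ccccc3)cc(OCc3ccccc3)c2C[C@H]1OCc1ccccc1 | intermediate
25 | [2,3-bis(benzyloxy)-5-[(2R,3R)-3,5,7-tris(benzyloxy)chroman-2-yl]-6-{(1E)-2-[(2R,3R)-3,5,7-tris(benzyloxy)chroman-2-yl]buta-1,3-dien-1-yl}phenyl]methanol | OCc1c(/C=C(\C=C)[C@H]2Oc3cc(OCc4ccccc4)cc(OCc4ccccc4)c3C[C@H]2OCc2ccccc2)c(cc(OCc2ccccc2)c1OCc1ccccc1)[C@H]1Oc2cc(OCc3ccccc3)cc(OCc3ccccc3)c2C[C@H]1OCc1ccccc1 | intermediate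
26 | B-alkyl-9-BBN adduct of 25 at the terminal vinyl carbon, with the benzylic hydroxyl as its 9-BBN borinate | C1CCC2CCCC1B2OCc1c(/C=C(\CCB2C3CCCC2CCC3)[C@H]2Oc3cc(OCc4ccccc4)cc(OCc4ccccc4)c3C[C@H]2OCc2ccccc2)c(cc(OCc2ccccc2)c1OCc1ccccc1)[C@H]1Oc2cc(OCc3ccccc3)cc(OCc3ccccc3)c2C[C@H]1OCc1ccccc1 | intermediate (not isolated)
27 | (3E)-4-{3,4-bis(benzyloxy)-2-(hydroxymethyl)-6-[(2R,3R)-3,5,7-tris(benzyloxy)chroman-2-yl]phenyl}-3-[(2R,3R)-3,5,7-tris(benzyloxy)chroman-2-yl]but-3-en-1-ol | OCc1c(/C=C(\CCO)[C@H]2Oc3cc(OCc4ccccc4)cc(OCc4ccccc4)c3C[C@H]2OCc2ccccc2)c(cc(OCc2ccccc2)c1OCc1ccccc1)[C@H]1Oc2cc(OCc3ccccc3)cc(OCc3ccccc3)c2C[C@H]1OCc1ccccc1 | intermediate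
28 | 2,3-bis(benzyloxy)-6-{(1E)-4-oxo-2-[(2R,3R)-3,5,7-tris(benzyloxy)chroman-2-yl]but-1-en-1-yl}-5-[(2R,3R)-3,5,7-tris(benzyloxy)chroman-2-yl]benzaldehyde | O=Cc1c(OCc2ccccc2)c(OCc2ccccc2)cc([C@H]2Oc3cc(OCc4ccccc4)cc(OCc4ccccc4)c3C[C@H]2OCc2ccccc2)c1/C=C(\CC=O)[C@H]2Oc3cc(OCc4ccccc4)cc(OCc4ccccc4)c3C[C@H]2OCc2ccccc2 | intermediate
29 | 3,4-bis(benzyloxy)-1,8-bis[(2R,3R)-3,5,7-tris(benzyloxy)chroman-2-yl]-6,7-dihydro-5H-benzo[7]annulene-5,6-diol (C-5/C-6 diastereomer mixture, cis expected) | OC1C(O)CC([C@H]2Oc3cc(OCc4ccccc4)cc(OCc4ccccc4)c3C[C@H]2OCc2ccccc2)=Cc2c([C@H]3Oc4cc(OCc5ccccc5)cc(OCc5ccccc5)c4C[C@H]3OCc3ccccc3)cc(OCc3ccccc3)c(OCc3ccccc3)c21 | intermediate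
30 | 3,4-bis(benzyloxy)-1,8-bis[(2R,3R)-3,5,7-tris(benzyloxy)chroman-2-yl]-5H-benzo[7]annulene-5,6(7H)-dione | O=C1C(=O)CC([C@H]2Oc3cc(OCc4ccccc4)cc(OCc4ccccc4)c3C[C@H]2OCc2ccccc2)=Cc2c([C@H]3Oc4cc(OCc5ccccc5)cc(OCc5ccccc5)c4C[C@H]3OCc3ccccc3)cc(OCc3ccccc3)c(OCc3ccccc3)c21 | intermediate (not isolated)
31 | 3,4-bis(benzyloxy)-5-hydroxy-1,8-bis[(2R,3R)-3,5,7-tris(benzyloxy)chroman-2-yl]-6H-benzo[7]annulen-6-one (octa-O-benzyltheaflavin) | O=c1cc([C@H]2Oc3cc(OCc4ccccc4)cc(OCc4ccccc4)c3C[C@H]2OCc2ccccc2)cc2c([C@H]3Oc4cc(OCc5ccccc5)cc(OCc5ccccc5)c4C[C@H]3OCc3ccccc3)cc(OCc3ccccc3)c(OCc3ccccc3)c2c1O | intermediate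
32 | theaflavin, 3,4,5-trihydroxy-1,8-bis[(2R,3R)-3,5,7-trihydroxychroman-2-yl]-6H-benzo[7]annulen-6-one | O=c1cc([C@H]2Oc3cc(O)cc(O)c3C[C@H]2O)cc2c([C@H]3Oc4cc(O)cc(O)c4C[C@H]3O)cc(O)c(O)c2c1O | target

**Step count and risks**

Total step count: 22 steps. Longest linear sequence: 17 steps (steps 1–5, then 11–22, from 1,3,5-trifluorobenzene).

Steps most likely to fail:

Step 20 (pinacol ring closure). The ketyl may be reduced further to the benzylic alcohol, or couple between molecules, faster than it closes the seven-membered ring. The fallback sets out from 28 and forms the same a–g bond by acyl-anion rather than ketyl umpolung. An azolium-carbene-catalysed intramolecular crossed benzoin reaction (triazolium precatalyst, Et3N, THF, rt) would let the Breslow intermediate of the unhindered aliphatic aldehyde add to the hindered aryl aldehyde, giving the seven-membered α-hydroxy ketone F1. A single Swern oxidation of F1 gives diketone 30, which tautomerises to 31, where the route is rejoined.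

Step 16 (carbomagnesiation). Vinyl transfer to the hindered aryl alkyne may be sluggish or lose its regiochemical bias, or the benzylic alkoxide may add to the alkyne instead. The fallback sets out from 22 and uses hydroxyl-directed trans-hydrostannation (Bu3SnH, [Cp*RuCl]4 cat., CH2Cl2). This places tin on the alkyne carbon next to the carbinol and hydrogen anti to it, giving the alkenylstannane F2. Iodine in CH2Cl2 then replaces tin with retention to give the alkenyl iodide F3. Suzuki–Miyaura coupling of F3 with vinylboronic acid pinacol ester (PdCl2(dppf), K3PO4, THF/H2O) returns dienol 24 with the same alkene geometry.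

Step 11 (aryl addition). Chelation may not discriminate the two faces of the aldehyde well enough, giving poor facial selectivity at the new carbinol. The fallback sets out from 18 as obtained in admixture with its carbinol epimer F4. The mixture would be oxidised with Dess–Martin periodinane to the aryl ketone F5. Corey–Bakshi–Shibata reduction (oxazaborolidine catalyst, BH3·SMe2; the (R)-catalyst if the aryl group behaves as the larger substituent) would then set the carbinol centre under reagent control and return 18.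

Further compounds
F1 | step 20 | 3,4-bis(benzyloxy)-5-hydroxy-1,8-bis[(2R,3R)-3,5,7-tris(benzyloxy)chroman-2-yl]-5,7-dihydro-6H-benzo[7]annulen-6-one (carbinol centre unassigned) | OC1C(=O)CC([C@H]2Oc3cc(OCc4ccccc4)cc(OCc4ccccc4)c3C[C@H]2OCc2ccccc2)=Cc2c([C@H]3Oc4cc(OCc5ccccc5)cc(OCc5ccccc5)c4C[C@H]3OCc3ccccc3)cc(OCc3ccccc3)c(OCc3ccccc3)c21
F2 | step 16 | (1Z,3S,4R)-4-(benzyloxy)-5-[2,4-bis(benzyloxy)-6-fluorophenyl]-1-{3,4-bis(benzyloxy)-2-(hydroxymethyl)-6-[(2R,3R)-3,5,7-tris(benzyloxy)chroman-2-yl]phenyl}-2-(tributylstannyl)pent-1-en-3-ol | OCc1c(/C=C(\[Sn](CCCC)(CCCC)CCCC)[C@@H](O)[C@H](OCc2ccccc2)Cc2c(F)cc(OCc3ccccc3)cc2OCc2ccccc2)c(cc(OCc2ccccc2)c1OCc1ccccc1)[C@H]1Oc2cc(OCc3ccccc3)cc(OCc3ccccc3)c2C[C@H]1OCc1ccccc1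
F3 | step 16 | (1Z,3S,4R)-4-(benzyloxy)-5-[2,4-bis(benzyloxy)-6-fluorophenyl]-1-{3,4-bis(benzyloxy)-2-(hydroxymethyl)-6-[(2R,3R)-3,5,7-tris(benzyloxy)chroman-2-yl]phenyl}-2-iodopent-1-en-3-ol | OCc1c(/C=C(\I)[C@@H](O)[C@H](OCc2ccccc2)Cc2c(F)cc(OCc3ccccc3)cc2OCc2ccccc2)c(cc(OCc2ccccc2)c1OCc1ccccc1)[C@H]1Oc2cc(OCc3ccccc3)cc(OCc3ccccc3)c2C[C@H]1OCc1ccccc1
F4 | step 11 | (1S,2R)-2-(benzyloxy)-3-[2,4-bis(benzyloxy)-6-fluorophenyl]-1-[5,6-bis(benzyloxy)-2,2-dimethyl-4H-1,3-benzodioxin-8-yl]propan-1-ol | CC1(C)OCc2c(O1)c(cc(OCc1ccccc1)c2OCc1ccccc1)[C@H](O)[C@H](OCc1ccccc1)Cc1c(F)cc(OCc2ccccc2)cc1OCc1ccccc1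
F5 | step 11 | (2R)-2-(benzyloxy)-3-[2,4-bis(benzyloxy)-6-fluorophenyl]-1-[5,6-bis(benzyloxy)-2,2-dimethyl-4H-1,3-benzodioxin-8-yl]propan-1-one | CC1(C)OCc2c(O1)c(cc(OCc1ccccc1)c2OCc1ccccc1)C(=O)[C@H](OCc1ccccc1)Cc1c(F)cc(OCc2ccccc2)cc1OCc1ccccc1
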